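**Plan**

- Retrosynthesis: cut (a) the six aryl O–Si bonds of a hexakis(triisopropylsilyl) ether, (b) the stilbene C=C (Horner–Wadsworth–Emmons), (c) together the dioxane bonds C2–C3 and O4–C4a, (d) the benzylic O1–CH2 ether bond (Mitsunobu).
- Forward: a 3,5-bis(silyloxy)benzyl alcohol is joined to 3-fluoro-4-hydroxybenzaldehyde (ring A, aldehyde then masked as its dimethyl acetal). The dioxane ring is annulated onto ring A in one anionic operation with 3,4-bis(silyloxy)benzaldehyde. The aldehyde is unmasked, the styryl arm is added, and the silyl groups are removed last.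
- Enabling feature: in the ring segment O1–C2H(Ar)–C3H(Ar)–O4–C4a, C2 is benzylic and α-aryloxy, so it can carry a carbanion, and C3–O4 is an aldehyde C=O in disguise. C4a is the ring-A carbon ortho to O1, so the alkoxide born at O4 when C2 adds to the aldehyde sits six atoms from a C–F carbon and closes the ring by SNAr.
- Stereochemistry: C2 (R) from a chiral bis(oxazoline) on lithium; C3 (R) from the lithium-bridged threo addition; both are retained in the ring closure (threo gives trans). The alkene is E from the phosphonate olefination.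

Key step: step 6

Assumption: the (S,S)-bis(oxazoline) is taken to give the R configuration at the lithiated carbon; if the sense proves opposite, the (R,R)-ligand is used with no other change.
Abbreviations: TIPSO = triisopropylsilyloxy, OSi(i-Pr)3; benzodioxine locants are O1, C2, C3, O4, C4a, C5 to C8, C8a.

Step 1
Reactants: 1 3,5-dihydroxybenzaldehyde
Product: 2 3,5-bis(TIPSO)benzaldehyde
Conditions: TIPSCl, imidazole, DMF, rt
Reagents that add atoms: triisopropylsilyl chloride, CC(C)[Si](Cl)(C(C)C)C(C)C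
Why: Imidazole-promoted O-silylation of both phenols installs bulky, non-coordinating silyl ethers that tolerate t-BuLi and hinder ring lithiation in the key step.

Step 2
Reactants: 2 3,5-bis(TIPSO)benzaldehyde
Product: 3 [3,5-bis(TIPSO)phenyl]methanol
Conditions: NaBH4, EtOH/THF, 0 °C
Reagents that add atoms: none
Why: Borohydride reduction of the aryl aldehyde gives the benzyl alcohol and leaves aryl silyl ethers untouched.

Step 3
Reactants: 3 [3,5-bis(TIPSO)phenyl]methanol; 4 3-fluoro-4-hydroxybenzaldehyde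
Product: 5 4-{[3,5-bis(TIPSO)phenyl]methoxy}-3-fluorobenzaldehyde
Conditions: PPh3, DIAD, THF, 0 °C to rt
Reagents that add atoms: none
Why: Mitsunobu etherification of a primary benzylic alcohol with an acidic phenol (para-formyl, ortho-fluoro) forms the aryl benzyl ether under neutral conditions that spare the aryl silyl ethers.

Step 4
Reactants: 5 4-{[3,5-bis(TIPSO)phenyl]methoxy}-3-fluorobenzaldehyde
Product: 6 1-(dimethoxymethyl)-3-fluoro-4-{[3,5-bis(TIPSO)phenyl]methoxy}benzene
Conditions: HC(OMe)3, MeOH, PPTS (cat.), rt; Et3N quench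
Reagents that add atoms: trimethyl orthoformate, COC(OC)OC
Why: Acid-catalysed acetalization with orthoformate as water scavenger masks the aldehyde, so that it is inert to t-BuLi and no longer a π-acceptor on ring A during the annulation.

Step 5
Reactants: 7 3,4-dihydroxybenzaldehyde
Product: 8 3,4-bis(TIPSO)benzaldehyde
Conditions: TIPSCl, imidazole, DMAP (cat.), DMF, 40 °C
Reagents that add atoms: triisopropylsilyl chloride, CC(C)[Si](Cl)(C(C)C)C(C)C
Why: O-Silylation of the catechol gives an aldehyde partner without acidic hydrogens or lithium-chelating protecting groups.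

Step 6
Reactants: 6 1-(dimethoxymethyl)-3-fluoro-4-{[3,5-bis(TIPSO)phenyl]methoxy}benzene; 8 3,4-bis(TIPSO)benzaldehyde
Product: 11 (2R,3R)-3-[3,4-bis(TIPSO)phenyl]-2-[3,5-bis(TIPSO)phenyl]-6-(dimethoxymethyl)-2,3-dihydro-1,4-benzodioxine, via benzylic organolithium 9 (not isolated), via threo lithium alkoxide 10 (not isolated)
Conditions: t-BuLi, (S,S)-i-Pr-bis(oxazoline) [2,2'-(propane-2,2-diyl)bis((4S)-4-isopropyl-4,5-dihydrooxazole)], Et2O/hexane, −78 °C; then 8, −78 °C; then KOt-Bu (0.3 equiv), DMPU/THF, −78 to 50 °C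
Reagents that add atoms: none
Why: Proposed new method: the bis(oxazoline)-bound t-BuLi removes a benzylic O–CH2 hydrogen of 6 (the C–H flanked by aryl and aryloxy) to give the configurationally labile α-aryloxybenzyllithium 9, in which the C2-symmetric ligand on lithium selects one diastereomeric ion pair (dynamic resolution) and so should fix C2 as R when the carbanion is captured. Capture by aldehyde 8 through a lithium-bridged closed transition state (lithium held by the carbonyl oxygen and the α-oxygen, the two aryl groups anti) forms the C2–C3 bond and should give the threo lithium alkoxide 10, so C3 is set by this relative topicity. Potassium/DMPU activation then lets the alkoxide attack the ortho C–F carbon of ring A by intramolecular addition–elimination (SNAr through a Meisenheimer anion; six-membered ring, formally 6-exo-trig), which forms O4–C4a with retention at both sp3 carbons, so threo becomes trans-(2R,3R) and fluoride leaves as LiF. The closest known reaction types are α-lithiation and electrophile trapping of aryl benzyl ethers at −78 °C, bis(oxazoline)-controlled enantioselective substitutions of α-alkoxybenzyllithiums, and alkoxide SNAr ring closures on fluoroarenes; their union into one enantioselective annulation with an aldehyde is the untested part. The step needs benzylic rather than ring deprotonation (bulky, non-coordinating silyl ethers and low temperature), capture before [1,2]-Wittig aryl migration (−78 °C, weakly polar medium), and attack at C–F rather than ipso Smiles attack at the ether carbon (the acetal, unlike a free aldehyde, does not activate that position).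

Step 7
Reactants: 11 (2R,3R)-3-[3,4-bis(TIPSO)phenyl]-2-[3,5-bis(TIPSO)phenyl]-6-(dimethoxymethyl)-2,3-dihydro-1,4-benzodioxine
Product: 12 (2R,3R)-3-[3,4-bis(TIPSO)phenyl]-2-[3,5-bis(TIPSO)phenyl]-2,3-dihydro-1,4-benzodioxine-6-carbaldehyde
Conditions: PPTS (cat.), acetone/H2O, rt
Reagents that add atoms: water, O
Why: Mild acid-catalysed acetal hydrolysis returns the aldehyde, and the aryl silyl ethers and the benzodioxane should be stable at this acidity.

Step 8
Reactants: 3 [3,5-bis(TIPSO)phenyl]methanol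
Product: 13 1-(bromomethyl)-3,5-bis(TIPSO)benzene
Conditions: CBr4, PPh3, CH2Cl2, 0 °C
Reagents that add atoms: carbon tetrabromide, BrC(Br)(Br)Br
Why: The Appel reaction converts the benzylic alcohol to the bromide under neutral conditions.

Step 9
Reactants: 13 1-(bromomethyl)-3,5-bis(TIPSO)benzene
Product: 14 diethyl {[3,5-bis(TIPSO)phenyl]methyl}phosphonate
Conditions: P(OEt)3 (neat), 130 °C
Reagents that add atoms: triethyl phosphite, CCOP(OCC)OCC
Why: Michaelis–Arbuzov reaction of the benzylic bromide with triethyl phosphite gives the phosphonate, with bromoethane distilling off.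

Step 10
Reactants: 12 (2R,3R)-3-[3,4-bis(TIPSO)phenyl]-2-[3,5-bis(TIPSO)phenyl]-2,3-dihydro-1,4-benzodioxine-6-carbaldehyde; 14 diethyl {[3,5-bis(TIPSO)phenyl]methyl}phosphonate
Product: 15 (2R,3R)-3-[3,4-bis(TIPSO)phenyl]-2-[3,5-bis(TIPSO)phenyl]-6-{(E)-2-[3,5-bis(TIPSO)phenyl]ethenyl}-2,3-dihydro-1,4-benzodioxine
Conditions: NaH, 15-crown-5 (cat.), THF, 0 °C to rt
Reagents that add atoms: none
Why: Horner–Wadsworth–Emmons olefination of the aryl aldehyde with the benzylic phosphonate anion should give the (E)-stilbene through the favoured anti elimination pathway, and the ring stereocenters carry no hydrogen acidic enough to be touched.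

Step 11
Reactants: 15 (2R,3R)-3-[3,4-bis(TIPSO)phenyl]-2-[3,5-bis(TIPSO)phenyl]-6-{(E)-2-[3,5-bis(TIPSO)phenyl]ethenyl}-2,3-dihydro-1,4-benzodioxine
Product: 16 cassigarol E
Conditions: Bu4NF, AcOH, THF, 0 °C to rt, argon
Reagents that add atoms: none
Why: Fluoride-mediated cleavage of the six aryl silyl ethers, buffered with acetic acid so that the catechol and resorcinol anions are not oxidized, should free the target without touching the stereocenters or the alkene.

**Compound list**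

1 | 3,5-dihydroxybenzaldehyde | O=Cc1cc(O)cc(O)c1 | starting material
2 | 3,5-bis(TIPSO)benzaldehyde | O=Cc1cc(O[Si](C(C)C)(C(C)C)C(C)C)cc(O[Si](C(C)C)(C(C)C)C(C)C)c1 | intermediate
3 | [3,5-bis(TIPSO)phenyl]methanol | OCc1cc(O[Si](C(C)C)(C(C)C)C(C)C)cc(O[Si](C(C)C)(C(C)C)C(C)C)c1 | intermediate
4 | 3-fluoro-4-hydroxybenzaldehyde | O=Cc1ccc(O)c(F)c1 | starting material
5 | 4-{[3,5-bis(TIPSO)phenyl]methoxy}-3-fluorobenzaldehyde | O=Cc1ccc(OCc2cc(O[Si](C(C)C)(C(C)C)C(C)C)cc(O[Si](C(C)C)(C(C)C)C(C)C)c2)c(F)c1 | intermediate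
6 | 1-(dimethoxymethyl)-3-fluoro-4-{[3,5-bis(TIPSO)phenyl]methoxy}benzene | COC(OC)c1ccc(OCc2cc(O[Si](C(C)C)(C(C)C)C(C)C)cc(O[Si](C(C)C)(C(C)C)C(C)C)c2)c(F)c1 | intermediate
7 | 3,4-dihydroxybenzaldehyde | O=Cc1ccc(O)c(O)c1 | starting material
8 | 3,4-bis(TIPSO)benzaldehyde | O=Cc1ccc(O[Si](C(C)C)(C(C)C)C(C)C)c(O[Si](C(C)C)(C(C)C)C(C)C)c1 | intermediate
9 | {[3,5-bis(TIPSO)phenyl][4-(dimethoxymethyl)-2-fluorophenoxy]methyl}lithium (ligand-bound, not isolated) | [Li]C(Oc1ccc(C(OC)OC)cc1F)c1cc(O[Si](C(C)C)(C(C)C)C(C)C)cc(O[Si](C(C)C)(C(C)C)C(C)C)c1 | intermediate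
10 | lithium (1R,2R)-1-[3,4-bis(TIPSO)phenyl]-2-[3,5-bis(TIPSO)phenyl]-2-[4-(dimethoxymethyl)-2-fluorophenoxy]ethan-1-olate (not isolated) | [Li]O[C@H](c1ccc(O[Si](C(C)C)(C(C)C)C(C)C)c(O[Si](C(C)C)(C(C)C)C(C)C)c1)[C@@H](c1cc(O[Si](C(C)C)(C(C)C)C(C)C)cc(O[Si](C(C)C)(C(C)C)C(C)C)c1)Oc1ccc(C(OC)OC)cc1F | intermediate
11 | (2R,3R)-3-[3,4-bis(TIPSO)phenyl]-2-[3,5-bis(TIPSO)phenyl]-6-(dimethoxymethyl)-2,3-dihydro-1,4-benzodioxine | COC(OC)c1ccc2c(c1)O[C@H](c1ccc(O[Si](C(C)C)(C(C)C)C(C)C)c(O[Si](C(C)C)(C(C)C)C(C)C)c1)[C@@H](c1cc(O[Si](C(C)C)(C(C)C)C(C)C)cc(O[Si](C(C)C)(C(C)C)C(C)C)c1)O2 | intermediate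
12 | (2R,3R)-3-[3,4-bis(TIPSO)phenyl]-2-[3,5-bis(TIPSO)phenyl]-2,3-dihydro-1,4-benzodioxine-6-carbaldehyde | O=Cc1ccc2c(c1)O[C@H](c1ccc(O[Si](C(C)C)(C(C)C)C(C)C)c(O[Si](C(C)C)(C(C)C)C(C)C)c1)[C@@H](c1cc(O[Si](C(C)C)(C(C)C)C(C)C)cc(O[Si](C(C)C)(C(C)C)C(C)C)c1)O2 | intermediate
13 | 1-(bromomethyl)-3,5-bis(TIPSO)benzene | BrCc1cc(O[Si](C(C)C)(C(C)C)C(C)C)cc(O[Si](C(C)C)(C(C)C)C(C)C)c1 | intermediate
14 | diethyl {[3,5-bis(TIPSO)phenyl]methyl}phosphonate | CCOP(=O)(OCC)Cc1cc(O[Si](C(C)C)(C(C)C)C(C)C)cc(O[Si](C(C)C)(C(C)C)C(C)C)c1 | intermediate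
15 | (2R,3R)-3-[3,4-bis(TIPSO)phenyl]-2-[3,5-bis(TIPSO)phenyl]-6-{(E)-2-[3,5-bis(TIPSO)phenyl]ethenyl}-2,3-dihydro-1,4-benzodioxine | CC(C)[Si](C(C)C)(C(C)C)Oc1cc(O[Si](C(C)C)(C(C)C)C(C)C)cc(/C=C/c2ccc3c(c2)O[C@H](c2ccc(O[Si](C(C)C)(C(C)C)C(C)C)c(O[Si](C(C)C)(C(C)C)C(C)C)c2)[C@@H](c2cc(O[Si](C(C)C)(C(C)C)C(C)C)cc(O[Si](C(C)C)(C(C)C)C(C)C)c2)O3)c1 | intermediate
16 | cassigarol E, 5-{(E)-2-[(2R,3R)-3-(3,4-dihydroxyphenyl)-2-(3,5-dihydroxyphenyl)-2,3-dihydro-1,4-benzodioxin-6-yl]ethenyl}benzene-1,3-diol | Oc1cc(O)cc(/C=C/c2ccc3c(c2)O[C@H](c2ccc(O)c(O)c2)[C@@H](c2cc(O)cc(O)c2)O3)c1 | target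

**Totals and risks**

Total step count: 11. Longest linear sequence: 8 (steps 1, 2, 3, 4, 6, 7, 10, 11).

Steps most likely to fail:

Step 6 (Proposed new method). What may go wrong: substrate oxygens may displace the chiral ligand from lithium and erode the absolute control; a non-bridged addition would give the erythro alkoxide and hence the cis ring; ring lithiation ortho to fluorine may compete; aryl silyl groups may be lost in the warm alkoxide stage. Fallback with known chemistry, setting out from 6 and 8 and coming back at 11: lithiation of 6 with t-BuLi in THF at −78 °C without ligand and addition to 8 give the racemic alcohol as a diastereomer mixture, 1-[3,4-bis(TIPSO)phenyl]-2-[3,5-bis(TIPSO)phenyl]-2-[4-(dimethoxymethyl)-2-fluorophenoxy]ethan-1-ol F1. Dess–Martin oxidation (NaHCO3, CH2Cl2) gives the ketone 1-[3,4-bis(TIPSO)phenyl]-2-[3,5-bis(TIPSO)phenyl]-2-[4-(dimethoxymethyl)-2-fluorophenoxy]ethan-1-one F2, whose α-aryloxy benzylic center epimerizes under mild base. Asymmetric transfer hydrogenation with dynamic kinetic resolution (Noyori–Ikariya type; RuCl[(S,S)-TsDPEN](p-cymene), amine-rich HCO2H/Et3N, DMF, 40 °C) should then set both centers and give the (1R,2R)-alcohol (1R,2R)-1-[3,4-bis(TIPSO)phenyl]-2-[3,5-bis(TIPSO)phenyl]-2-[4-(dimethoxymethyl)-2-fluorophenoxy]ethan-1-ol F3, by analogy with benzoin-type substrates. F3 is closed in a separate alkoxide SNAr step (KOt-Bu, DMPU/THF, 50 °C) to give 11.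

Step 11. What may go wrong: oxidative degradation of the catechol and resorcinol anions once freed, and incomplete removal of the two crowded ortho silyl groups, which would leave a mixture that is hard to purify at the polyphenol stage. Fallback, setting out from 15 and coming back at 16: desilylation with Bu4NF/AcOH is followed in the same flask by Ac2O/pyridine, so that the product is isolated and purified as the air-stable cassigarol E hexaacetate F6. Catalytic NaOMe in degassed MeOH at 0 °C with an acidic resin quench then releases 16.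

Step 10. What may go wrong: silyl cleavage or migration caused by the basic phosphonate anion, sluggish addition to the electron-rich aldehyde, and erosion of the E geometry. Fallback, setting out from 12 and 2 and coming back at 15: Wittig methylenation with preformed Ph3P=CH2 (THF, −78 to 0 °C) converts 12 into (2R,3R)-3-[3,4-bis(TIPSO)phenyl]-2-[3,5-bis(TIPSO)phenyl]-6-ethenyl-2,3-dihydro-1,4-benzodioxine F4 and 2 into 1-ethenyl-3,5-bis(TIPSO)benzene F5. Cross-metathesis of F4 with an excess of F5 (second-generation Grubbs catalyst, CH2Cl2, 40 °C) should give 15 as the thermodynamically favoured E alkene under neutral conditions.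

Further compounds
F1 | step 6 | 1-[3,4-bis(TIPSO)phenyl]-2-[3,5-bis(TIPSO)phenyl]-2-[4-(dimethoxymethyl)-2-fluorophenoxy]ethan-1-ol (racemic, both diastereomers) | OC(c1ccc(O[Si](C(C)C)(C(C)C)C(C)C)c(O[Si](C(C)C)(C(C)C)C(C)C)c1)C(c1cc(O[Si](C(C)C)(C(C)C)C(C)C)cc(O[Si](C(C)C)(C(C)C)C(C)C)c1)Oc1ccc(C(OC)OC)cc1F
F2 | step 6 | 1-[3,4-bis(TIPSO)phenyl]-2-[3,5-bis(TIPSO)phenyl]-2-[4-(dimethoxymethyl)-2-fluorophenoxy]ethan-1-one (racemic) | O=C(c1ccc(O[Si](C(C)C)(C(C)C)C(C)C)c(O[Si](C(C)C)(C(C)C)C(C)C)c1)C(c1cc(O[Si](C(C)C)(C(C)C)C(C)C)cc(O[Si](C(C)C)(C(C)C)C(C)C)c1)Oc1ccc(C(OC)OC)cc1F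
F3 | step 6 | (1R,2R)-1-[3,4-bis(TIPSO)phenyl]-2-[3,5-bis(TIPSO)phenyl]-2-[4-(dimethoxymethyl)-2-fluorophenoxy]ethan-1-ol | O[C@H](c1ccc(O[Si](C(C)C)(C(C)C)C(C)C)c(O[Si](C(C)C)(C(C)C)C(C)C)c1)[C@@H](c1cc(O[Si](C(C)C)(C(C)C)C(C)C)cc(O[Si](C(C)C)(C(C)C)C(C)C)c1)Oc1ccc(C(OC)OC)cc1F
F4 | step 10 | (2R,3R)-3-[3,4-bis(TIPSO)phenyl]-2-[3,5-bis(TIPSO)phenyl]-6-ethenyl-2,3-dihydro-1,4-benzodioxine | C=Cc1ccc2c(c1)O[C@H](c1ccc(O[Si](C(C)C)(C(C)C)C(C)C)c(O[Si](C(C)C)(C(C)C)C(C)C)c1)[C@@H](c1cc(O[Si](C(C)C)(C(C)C)C(C)C)cc(O[Si](C(C)C)(C(C)C)C(C)C)c1)O2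
F5 | step 10 | 1-ethenyl-3,5-bis(TIPSO)benzene | C=Cc1cc(O[Si](C(C)C)(C(C)C)C(C)C)cc(O[Si](C(C)C)(C(C)C)C(C)C)c1
F6 | step 11 | cassigarol E hexaacetate | CC(=O)Oc1cc(OC(C)=O)cc(/C=C/c2ccc3c(c2)O[C@H](c2ccc(OC(C)=O)c(OC(C)=O)c2)[C@@H](c2cc(OC(C)=O)cc(OC(C)=O)c2)O3)c1
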